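**Retrosynthetic overview**
1. The styryl orthoester cage (one carbon bound to O4, O6 and O15; a 1,3-dioxane through C4–C5–C6 and a 1,3-dioxolane through C4–C15) is opened last to a 4,6,15-triol and trimethyl orthocinnamate; the 4,15-diol is traced to a 4(15)-exocyclic alkene.
2. The strategy rests on ring B (C5–C6–C7–C8–C9–C10): O6 and O9 are para, the C10 methyl and C7 isopropyl sit as in carvacrol, and C10 is the α-carbon of an aldol between C9=O and the C1 carbinol.
3. Key disconnection: C5–C4 and C10–C1 are cut together, giving a carvacrol-derived p-quinone monoketal and 4-borylpent-4-enal (asymmetric conjugate alkenylation, then aldol of the C10 enolate).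
4. Ring order: ring B (the dearomatized arene), then ring A (the annulation), then the dioxolane and dioxane rings of the cage.
5. Stereocontrol: the catalyst sets C5 and the tether relays it to C10 and C1; C5 is then inverted by protonation anti to the C10 methyl, and C7, C6, C9 and C4 follow from the rigid trans-decalin.

Key step: step 7

**Remarks on the chemistry (assumptions)**
- Eudesmane numbering is used (decalin C1–C10, C14 = methyl on C10, C15 on C4); "methyl face" means the face that carries C14.
- The sense of induction of the chiral diene cannot be assigned in advance; (R,R)-Ph-bod is written, and its antipode would be used if the annulation product proved enantiomeric.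
- Ketal hydrolysis and C5 inversion are kept as two operations (steps 9 and 10). Equilibrating conditions on a C6 ketone with an enolizable H5 would draw the 4(15)-alkene into conjugation, so C5 and C7 are set by kinetic protonations whose sense coincides with the thermodynamic one.

**Route**

Step 1
Reactants: 1 carvacrol (5-isopropyl-2-methylphenol)
Product: 3 4,4-dimethoxy-5-isopropyl-2-methylcyclohexa-2,5-dienone (p-quinone monoketal), via 4-methoxy-5-isopropyl-2-methylphenol 2 (not isolated)
Conditions: PhI(OAc)2 (2.2 equiv), MeOH, 0 °C to rt
Reagents that add atoms: methanol (CO)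
Why: Two successive trivalent-iodine oxidations in methanol (oxidative dearomatization) first methoxylate the free para position to give 2 and then oxidize 2 again with methanol capture to the p-quinone monoketal, and no stereocentre is formed.

Step 2
Reactants: 4 pent-4-yn-1-ol
Product: 5 tert-butyl(pent-4-yn-1-yloxy)diphenylsilane
Conditions: TBDPSCl, imidazole, CH2Cl2, rt
Reagents that add atoms: tert-butyl(chloro)diphenylsilane (CC(C)(C)[Si](Cl)(c1ccccc1)c1ccccc1)
Why: Routine O-silylation, with the bulky diphenylsilyl ether chosen because it should tolerate the Lewis-acidic haloborane of the next step.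

Step 3
Reactants: 5 tert-butyl(pent-4-yn-1-yloxy)diphenylsilane
Product: 7 [(4-bromopent-4-en-1-yl)oxy](tert-butyl)diphenylsilane, via bromoalkenylborane 6 (not isolated)
Conditions: B-Br-9-BBN, CH2Cl2, 0 °C; then AcOH, 0 °C
Reagents that add atoms: B-bromo-9-borabicyclo[3.3.1]nonane (BrB1C2CCCC1CCC2)
Why: Markovnikov syn-bromoboration of the terminal alkyne puts boron on the terminal and bromine on the internal carbon, and protodeboronation of 6 with acetic acid leaves the 2-bromo-1-alkene.

Step 4
Reactants: 7 [(4-bromopent-4-en-1-yl)oxy](tert-butyl)diphenylsilane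
Product: 8 tert-butyldiphenyl{[4-(4,4,5,5-tetramethyl-1,3,2-dioxaborolan-2-yl)pent-4-en-1-yl]oxy}silane
Conditions: B2pin2, PdCl2(PPh3)2 (3 mol %), PPh3 (6 mol %), KOPh, toluene, 50 °C
Reagents that add atoms: bis(pinacolato)diboron (CC1(C)OB(OC1(C)C)B1OC(C)(C)C(C)(C)O1)
Why: Miyaura borylation of an alkenyl bromide (oxidative addition to zerovalent palladium, phenoxide-assisted transmetalation with the diboron, reductive elimination) should give the 1,1-disubstituted alkenyl boronate with the silyl ether untouched.

Step 5
Reactants: 8 silyl ether boronate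
Product: 9 4-(4,4,5,5-tetramethyl-1,3,2-dioxaborolan-2-yl)pent-4-en-1-ol
Conditions: Bu4NF, AcOH (1:1), THF, 0 °C to rt
Reagents that add atoms: none
Why: Fluoride desilylation buffered with acetic acid should free the primary alcohol without degrading the alkenyl boronate.

Step 6
Reactants: 9 4-(pinacolboryl)pent-4-en-1-ol
Product: 10 4-(4,4,5,5-tetramethyl-1,3,2-dioxaborolan-2-yl)pent-4-enal (supplies C15, C4, C3, C2, C1 and O1)
Conditions: Dess–Martin periodinane, CH2Cl2, 0 °C to rt
Reagents that add atoms: none
Why: Dess–Martin oxidation of a primary alcohol stops at the aldehyde under near-neutral conditions that leave the alkenyl boronate intact.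

Step 7
Reactants: 3 p-quinone monoketal; 10 4-(pinacolboryl)pent-4-enal
Product: 13 cis-fused annulation product (1S,5S,10S)-1-hydroxy-6,6-dimethoxyeudesma-4(15),7-dien-9-one (H5 and 1-OH both on the methyl face), via alkenylrhodium species 11 (not isolated), via rhodium enolate 12 (not isolated)
Conditions: [RhCl(C2H4)2]2 (2.5 mol %), (R,R)-Ph-bod [(1R,4R)-2,5-diphenylbicyclo[2.2.2]octa-2,5-diene] (5.5 mol %), KOH (10 mol %), H2O (2 equiv), 1,4-dioxane, 30 °C
Reagents that add atoms: none
Why: Proposed new method: transmetalation of 10 to the hydroxorhodium–diene complex (monovalent rhodium) gives alkenylrhodium 11, which inserts the C5=C10 enone of 3 at C5 to give the oxa-π-allyl rhodium enolate 12, and this enolate adds through a chair-like, rhodium-bridged (Zimmerman–Traxler) transition state to the aldehyde held three atoms away before water cleaves the Rh–O bond and returns the catalyst. The closest known reaction types are the Hayashi–Miyaura asymmetric 1,4-addition of alkenylboron reagents to cyclic enones and quinone monoketals and rhodium-catalysed conjugate addition–aldol cascades; untested is their union on an α-methyl quinone monoketal with the aldehyde carried by the boron reagent. The C5–C4 bond is formed intermolecularly and ring A is closed by the C10–C1 aldol in a 6-(enolendo)-exo-trig mode. C5 is set by the chiral diene, which selects one enantioface of the achiral dienone; C10 follows because the short tether reaches only the enolate face that carries C4 (cis fusion, new bond axial on ring B), and C1 follows from the chair transition state with the tether carbon equatorial, which puts O1 gauche to C9 and on the side of the C10 methyl. The step needs regioselectivity and a surviving enolate: C7, the other β-carbon, is blocked by isopropyl, the enolate can form only across C9–C10, and the C6 ketal prevents tautomerization to a hydroquinone, so the quaternary carbon can be built and the aldol product can neither dehydrate nor aromatize. Water is held to about two equivalents so that protonation of 12 should not outrun ring closure.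

Step 8
Reactants: 13 cis-fused annulation product
Product: 14 (1S,5S,10S)-1-(tert-butyldimethylsilyloxy)-6,6-dimethoxyeudesma-4(15),7-dien-9-one
Conditions: TBSOTf, 2,6-lutidine, CH2Cl2, −78 to 0 °C
Reagents that add atoms: tert-butyldimethylsilyl triflate (CC(C)(C)[Si](C)(C)OS(=O)(=O)C(F)(F)F)
Why: Silyl triflate silylation of the hindered neopentyl-type secondary alcohol caps the β-hydroxy ketone so that retro-aldol cleavage of the C10–C1 bond is blocked in the later basic steps.

Step 9
Reactants: 14 silyl ether ketal
Product: 15 cis-fused (1S,5S,10S)-1-(tert-butyldimethylsilyloxy)eudesma-4(15),7-diene-6,9-dione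
Conditions: oxalic acid, THF–H2O, 0 °C to rt (used crude)
Reagents that add atoms: water (O)
Why: Mild acid hydrolysis of the dimethyl ketal (as labile as a quinone monoketal) should unveil the C6 ketone under conditions too gentle to enolize it toward C5 or to cleave the silyl ether, while the quaternary C10 rules out aromatization.

Step 10
Reactants: 15 cis-fused ene-dione
Product: 17 trans-fused (1S,5R,10S)-1-(tert-butyldimethylsilyloxy)eudesma-4(15),7-diene-6,9-dione, via lithium dienolate 16 (not isolated)
Conditions: LiN(SiMe3)2 (1.1 equiv), THF, −78 °C; then AcOH in THF, −78 °C (used at once)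
Reagents that add atoms: none
Why: H5 is the only α-hydrogen of either ketone, so deprotonation gives the extended dienolate 16, and kinetic protonation of a metal dienolate occurs at the α-carbon (deconjugative protonation), here from the face opposite the pseudo-axial C10 methyl, which should place H5 anti to the methyl (the trans fusion, also the more stable one) and keep the 4(15)-alkene out of conjugation.

Step 11
Reactants: 17 trans-fused ene-dione
Product: 19 (1S,5R,7R,10S)-1-(tert-butyldimethylsilyloxy)eudesm-4(15)-ene-6,9-dione, via dienediol 18 (not isolated)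
Conditions: Zn dust, AcOH, rt
Reagents that add atoms: none
Why: Zinc reduction of the ene-dione gives dienediol 18, whose ketonization in the rigid trans-decalin should protonate C7 axially through a chair-like transition state from the face opposite the C10 methyl, placing the isopropyl group equatorial on the methyl face (also the thermodynamically preferred arrangement), while acetic acid at room temperature is too weak to enolize C5.

Step 12
Reactants: 19 saturated trans-fused diketone
Product: 20 (1S,5R,6R,7R,9R,10R)-1-(tert-butyldimethylsilyloxy)eudesm-4(15)-ene-6,9-diol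
Conditions: Li, NH3(l), THF, EtOH, −78 °C; then NH4Cl
Reagents that add atoms: none
Why: Dissolving-metal (Birch-type) ketone reduction operates under thermodynamic control and should give both equatorial alcohols (6-OH on the face opposite the C10 methyl, 9-OH on the methyl face), leaving the isolated alkene and the silyl ether alone, with the proton donor present at −78 °C to limit enolization.

Step 13
Reactants: 20 6,9-diol with 4(15)-alkene
Product: 21 (1S,4S,5R,6R,7R,9R,10R)-1-(tert-butyldimethylsilyloxy)eudesmane-4,6,9,15-tetraol
Conditions: OsO4 (2 mol %), NMO, acetone–H2O, rt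
Reagents that add atoms: osmium tetroxide, catalytic oxygen carrier (O=[Os](=O)(=O)=O); N-methylmorpholine N-oxide (C[N+]1([O-])CCOCC1); water (O)
Why: Upjohn dihydroxylation should take place on the face of the exocyclic alkene opposite the axial C10 methyl, which blocks the other face in a 1,3-diaxial sense, so that O4 becomes equatorial and C15 axial as the cage requires.

Step 14
Reactants: 22 (E)-cinnamonitrile
Product: 23 methyl (E)-cinnamimidate hydrochloride
Conditions: HCl (g), MeOH (1.1 equiv), Et2O, 0 °C
Reagents that add atoms: methanol (CO); hydrogen chloride (Cl)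
Why: Pinner reaction, in which the HCl-activated nitrile adds one methanol to give the imidate salt without touching the (E)-alkene.

Step 15
Reactants: 23 methyl (E)-cinnamimidate hydrochloride
Product: 24 trimethyl (E)-orthocinnamate
Conditions: dry MeOH (excess), rt; filter off NH4Cl
Reagents that add atoms: methanol (CO)
Why: Alcoholysis of the Pinner salt (Pinner orthoester synthesis) replaces the iminium nitrogen by two further methoxy groups, driven by precipitation of ammonium chloride.

Step 16
Reactants: 21 tetraol; 24 trimethyl (E)-orthocinnamate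
Product: 25 1-O-TBS orthoester (1S,4S,5R,6R,7R,9R,10R; orthoester carbon S), the 4,6,15-orthocinnamate cage with free 9-OH
Conditions: CSA (5 mol %), CH2Cl2, 4 Å MS, rt
Reagents that add atoms: none
Why: Acid-catalysed transorthoesterification exchanges the three methoxy groups for O15, O4 and O6, the only hydroxyls that can reach one carbon, closing the dioxolane and dioxane rings under thermodynamic control with removal of methanol, so O9–H stays free and the configuration of the orthoester carbon is dictated by the cage.

Step 17
Reactants: 25 1-O-TBS orthoester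
Product: 26 target CNP0252898.1 (1S,4S,5R,6R,7R,9R,10S; orthoester carbon S)
Conditions: Bu4NF, THF, 0 °C to rt
Reagents that add atoms: none
Why: Fluoride cleavage of the silyl ether frees the C1 hydroxyl under basic conditions to which the acid-labile orthoester is inert.

**Compound list**
1 | carvacrol (5-isopropyl-2-methylphenol) | Cc1ccc(C(C)C)cc1O | starting material
2 | 4-methoxy-5-isopropyl-2-methylphenol (not isolated) | COc1cc(C)c(O)cc1C(C)C | intermediate
3 | 4,4-dimethoxy-5-isopropyl-2-methylcyclohexa-2,5-dienone | COC1(OC)C=C(C)C(=O)C=C1C(C)C | intermediate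
4 | pent-4-yn-1-ol | C#CCCCO | starting material
5 | tert-butyl(pent-4-yn-1-yloxy)diphenylsilane | C#CCCCO[Si](c1ccccc1)(c1ccccc1)C(C)(C)C | intermediate
6 | (Z)-B-[2-bromo-5-(tert-butyldiphenylsilyloxy)pent-1-enyl]-9-borabicyclo[3.3.1]nonane (not isolated) | Br/C(CCCO[Si](c1ccccc1)(c1ccccc1)C(C)(C)C)=C\B1C2CCCC1CCC2 | intermediate
7 | [(4-bromopent-4-en-1-yl)oxy](tert-butyl)diphenylsilane | C=C(Br)CCCO[Si](c1ccccc1)(c1ccccc1)C(C)(C)C | intermediate
8 | tert-butyldiphenyl{[4-(pinacolboryl)pent-4-en-1-yl]oxy}silane | C=C(B1OC(C)(C)C(C)(C)O1)CCCO[Si](c1ccccc1)(c1ccccc1)C(C)(C)C | intermediate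
9 | 4-(pinacolboryl)pent-4-en-1-ol | C=C(B1OC(C)(C)C(C)(C)O1)CCCO | intermediate
10 | 4-(pinacolboryl)pent-4-enal | C=C(B1OC(C)(C)C(C)(C)O1)CCC=O | intermediate
11 | alkenylrhodium species, 5-oxopent-1-en-2-yl on rhodium, diene ligand not drawn (not isolated) | C=C([Rh])CCC=O | intermediate
12 | rhodium enolate of the C5 adduct, enolate across C9–C10, diene ligand not drawn (not isolated) | CC(C)C1=CC(O[Rh])=C(C)[C@H](C(=C)CCC=O)C1(OC)OC | intermediate
13 | (1S,5S,10S)-1-hydroxy-6,6-dimethoxyeudesma-4(15),7-dien-9-one, cis-fused, 1-OH on the methyl face | CC(C)C1=CC(=O)[C@@]2(C)[C@@H](C1(OC)OC)C(=C)CC[C@@H]2O | intermediate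
14 | 1-O-TBS ether of 13 | CC(C)C1=CC(=O)[C@@]2(C)[C@@H](C1(OC)OC)C(=C)CC[C@@H]2O[Si](C)(C)C(C)(C)C | intermediate
15 | cis-fused (1S,5S,10S)-1-(TBS-oxy)eudesma-4(15),7-diene-6,9-dione | CC(C)C1=CC(=O)[C@@]2(C)[C@@H](C1=O)C(=C)CC[C@@H]2O[Si](C)(C)C(C)(C)C | intermediate
16 | lithium dienolate, C5=C6–OLi conjugated with C4=C15 (not isolated) | CC(C)C1=CC(=O)[C@@]2(C)C(C(=C)CC[C@@H]2O[Si](C)(C)C(C)(C)C)=C1O[Li] | intermediate
17 | trans-fused (1S,5R,10S)-1-(TBS-oxy)eudesma-4(15),7-diene-6,9-dione | CC(C)C1=CC(=O)[C@@]2(C)[C@H](C1=O)C(=C)CC[C@@H]2O[Si](C)(C)C(C)(C)C | intermediate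
18 | dienediol, 1-(TBS-oxy)eudesma-4(15),6,8-triene-6,9-diol (not isolated) | CC(C)C1=C(O)[C@@H]2C(=C)CC[C@H](O[Si](C)(C)C(C)(C)C)[C@@]2(C)C(O)=C1 | intermediate
19 | (1S,5R,7R,10S)-1-(TBS-oxy)eudesm-4(15)-ene-6,9-dione, trans-fused, isopropyl equatorial | CC(C)[C@H]1CC(=O)[C@@]2(C)[C@H](C1=O)C(=C)CC[C@@H]2O[Si](C)(C)C(C)(C)C | intermediate
20 | (1S,5R,6R,7R,9R,10R)-1-(TBS-oxy)eudesm-4(15)-ene-6,9-diol, both hydroxyls equatorial | CC(C)[C@H]1C[C@@H](O)[C@@]2(C)[C@H]([C@@H]1O)C(=C)CC[C@@H]2O[Si](C)(C)C(C)(C)C | intermediate
21 | (1S,4S,5R,6R,7R,9R,10R)-1-(TBS-oxy)eudesmane-4,6,9,15-tetraol, O4 equatorial, C15 axial | CC(C)[C@H]1C[C@@H](O)[C@@]2(C)[C@H]([C@@H]1O)[C@](O)(CO)CC[C@@H]2O[Si](C)(C)C(C)(C)C | intermediate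
22 | (E)-cinnamonitrile | N#C/C=C/c1ccccc1 | starting material
23 | methyl (E)-cinnamimidate hydrochloride | COC(=[NH2+])/C=C/c1ccccc1.[Cl-] | intermediate
24 | trimethyl (E)-orthocinnamate | COC(OC)(OC)/C=C/c1ccccc1 | intermediate
25 | 1-O-TBS ether of the target, 4,6,15-orthocinnamate cage with free 9-OH | CC(C)[C@H]1C[C@@H](O)[C@@]2(C)[C@@H]3[C@@H]1O[C@]1(/C=C/c4ccccc4)OC[C@@]3(CC[C@@H]2O[Si](C)(C)C(C)(C)C)O1 | intermediate
26 | CNP0252898.1 | CC(C)[C@H]1C[C@@H](O)[C@@]2(C)[C@@H]3[C@@H]1O[C@]1(/C=C/c4ccccc4)OC[C@@]3(CC[C@@H]2O)O1 | target

**Step count**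
Total: 17 steps. Longest linear sequence: 14 steps (from 4 through steps 2–13, 16 and 17).

**Steps most likely to fail**

Step 7 (proposed new method). The rhodium enolate may be protonated by water before it closes ring A, or insertion into the α-methyl enone may be slow enough that the alkenylrhodium species is lost to protodeboronation or 1,2-addition to the free aldehyde; enantioface selection may also erode. Fallback: the two bonds are made in separate operations of known type, setting out from 3 and the silyl ether boronate 8 and coming back at 13. Ordinary aqueous rhodium/chiral diene 1,4-alkenylation ([RhCl(C2H4)2]2, (R,R)-Ph-bod, KOH, dioxane–H2O) should give the protonated conjugate adduct F1 (C5 set, the methyl-bearing carbon epimeric). Bu4NF/AcOH then frees the primary alcohol F2, and Dess–Martin oxidation gives the keto-aldehyde F3. KOH (catalytic) in MeOH at 0 °C closes ring A by intramolecular aldol of the C10 enolate onto the aldehyde, in the same cis sense, returning to 13.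

Step 10. The dienolate may be protonated at C15 instead of C5 (migration of the exocyclic alkene into conjugation with the C6 ketone) or on the methyl face (no inversion at C5). Fallback: the alkene is masked before the C6 ketone is unveiled, so that C5 can be equilibrated thermodynamically, setting out from 14 and coming back at 19. Radical thiol–ene addition of PhSH (AIBN, 80 °C) to the electron-rich 1,1-disubstituted alkene gives the primary sulfide F4 (C4 epimers, of no consequence). Aqueous HCl in THF hydrolyses the ketal and equilibrates C5 to the trans-fused ene-dione sulfide F5. Zn/AcOH gives the saturated diketone sulfide F6, in which C7 can also be equilibrated with mild base without risk to an alkene. mCPBA (1 equiv, −78 °C) gives the sulfoxide F7, and thermal syn-elimination (toluene, 110 °C, CaCO3), for which H4 is the only β-hydrogen, regenerates the 4(15)-alkene as 19.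

Step 15. Methanolysis of a conjugated Pinner salt may stall or be diverted to the amide or ester (Pinner cleavage, conjugate addition of methanol), so that the trimethyl orthoester is not obtained. Fallback: 24 is bypassed. Setting out from the imidate hydrochloride 23 and tetraol 21, the salt is condensed directly with the triol unit (CH2Cl2, rt), the classical imidate route to bicyclic orthoesters. The three hydroxyls displace methanol and ammonia (as its chloride), and the sequence comes back at 25; no new compound is made (F0).

**Further compounds**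
F1 | step 7 | 4,4-dimethoxy-3-isopropyl-6-methyl-5-[5-(tert-butyldiphenylsilyloxy)pent-1-en-2-yl]cyclohex-2-enone, C5 (eudesmane numbering) set, methyl-bearing carbon epimeric | CC(C)C1=CC(=O)C(C)[C@H](C(=C)CCCO[Si](c2ccccc2)(c2ccccc2)C(C)(C)C)C1(OC)OC
F2 | step 7 | 5-(5-hydroxypent-1-en-2-yl)-4,4-dimethoxy-3-isopropyl-6-methylcyclohex-2-enone | CC(C)C1=CC(=O)C(C)[C@H](C(=C)CCCO)C1(OC)OC
F3 | step 7 | 4-(6,6-dimethoxy-5-isopropyl-2-methyl-3-oxocyclohex-4-enyl)pent-4-enal (keto-aldehyde) | CC(C)C1=CC(=O)C(C)[C@H](C(=C)CCC=O)C1(OC)OC
F4 | step 10 | 15-(phenylthio)-4,15-dihydro derivative of 14 (C4 epimers) | CC(C)C1=CC(=O)[C@@]2(C)[C@@H](C1(OC)OC)C(CSc3ccccc3)CC[C@@H]2O[Si](C)(C)C(C)(C)C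
F5 | step 10 | trans-fused 15-(phenylthio)-1-(TBS-oxy)eudesm-7-ene-6,9-dione (C4 epimers) | CC(C)C1=CC(=O)[C@@]2(C)[C@H](C1=O)C(CSc3ccccc3)CC[C@@H]2O[Si](C)(C)C(C)(C)C
F6 | step 10 | trans-fused 15-(phenylthio)-1-(TBS-oxy)eudesmane-6,9-dione, isopropyl equatorial (C4 epimers) | CC(C)[C@H]1CC(=O)[C@@]2(C)[C@H](C1=O)C(CSc3ccccc3)CC[C@@H]2O[Si](C)(C)C(C)(C)C
F7 | step 10 | sulfoxide of F6 | CC(C)[C@H]1CC(=O)[C@@]2(C)[C@H](C1=O)C(CS(=O)c3ccccc3)CC[C@@H]2O[Si](C)(C)C(C)(C)C
F0 | step 15 | none | none
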